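**Red reading.** The target in the red run reached 19% of the substrate charged at 15.0 min, and I built my curve on that reading, which carries the scatter below. Four new flasks differ in free catalyst only.

| setting | grey | teal | red | cedar | alder | larch | birch |
|---|---|---|---|---|---|---|---|
| substrate | 0.26 M | 0.26 M | 0.26 M | 0.26 M | 0.26 M | 0.26 M | 0.26 M |
| reagent | 0.52 M | 0.52 M | 0.52 M | 0.520 M | 0.520 M | 0.520 M | 0.520 M |
| free catalyst | 0.018 mM | 0.094 mM | 0.41 mM | 0.020 mM | 0.060 mM | 0.20 mM | 0.50 mM |
| remark | run made earlier | run made earlier | run made earlier |  |  |  |  |
| time |  |  |  | 15 min | 15 min | 15 min | 15 min |

- grey (time / min: target / %): 1.33: 0; 4.00: 3; 8.00: 2; 10.0: 0; 15.0: 1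
- teal (time / min: target / %): 3.00: 0; 6.00: 6; 10.0: 2; 12.0: 5; 15.0: 4
- red (time / min: target / %): 1.33: 1; 2.50: 2; 4.00: 4; 8.00: 13; 15.0: 19

(standard deviation of a reading: 2 percentage points)

- "hardly changes" means that all values lie within two and a half points (for a concentration: within two and a half percent of the largest)

1. amount of target at the end, in percent of the substrate charged for cedar, alder, larch, birch, in this order
2. the shape of the row from first to last (rises, then falls / rises all the way / hardly changes / falls all the way / falls, then rises)

**The knee.** I drew the end amount against the catalyst charge. Taking the target's growth as proportional to catalyst, time and remaining substrate, red gave 1.95 mM, which I called the knee charge: the free catalyst charge that, on this reckoning, in 15 min, takes the substrate down by one factor of e through the formation of target. On the same reckoning, a longer time lowers it in proportion. Teal checks it, since its charge over the knee gives 4.83% against a reading of 4%.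

**The curve.** The line starts at the origin and its slope is one whole substrate charge per knee charge, so my first answers were 1.03%, 3.08%, 10.3% and 25.7%. Substrate runs down during a flask, so I multiplied each answer by the mean substrate left, one minus half the answer. For birch this gave 22.4%, and a further round gave 22.8%. Larch went to 9.78%, while cedar and alder stayed near 1.02% and 3.03%. The birch charge lies lower than the knee, so my row stays on the early bend of my curve. My curve levels at the whole substrate charge, taking one reagent per target, with reagent at twice the substrate as the excess and substrate as the limiting reagent.

**The forecast.** It gave 1%, 3%, 9.7% and 22.5%, a row that rises all the way, on the ground “So the reaction looks first order in free catalyst”. My last two values stand slightly above it.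

**The result.** The flasks gave 1.10%, 3.26%, 10.5% and 24.1%, a row that rises all the way, so the forecast held.

    catalyst intermediate A ⇌ catalyst intermediate B (K = 0.440, k = 67.0 min⁻¹)
    substrate + released group → side product (k = 0.180 M⁻¹ min⁻¹)
    catalyst intermediate D ⇌ free catalyst + target (K = 13.0 M, k = 210 min⁻¹)
    substrate + free catalyst ⇌ catalyst intermediate A (K = 4.40 M⁻¹, k = 68.0 M⁻¹ min⁻¹)
    catalyst intermediate C ⇌ released group + catalyst intermediate D (K = 0.120 M, k = 220 min⁻¹)
    reagent + catalyst intermediate B → catalyst intermediate C (k = 960 M⁻¹ min⁻¹)

**Time allowed.** Birch ended at 24.1% against my 22.8%, and the main reason for that end amount was the time allowed. At 150 min birch held 67.8%, a gain of 44 percentage points, which is 58% of what was missing. The knee carries over to cedar at that same time: there it falls to 0.195 mM, so the first answer is 10.3% and the second round 9.77%. The cedar flask held 10.3% of target at 150 min.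

The readings are simulated from invented constants.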